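**Retrosynthetic overview**
1. The target is (13Z)-2β-acetoxylabda-8(17),13-dien-15-oic acid (ring A = C1–C5 and C10, ring B = C5–C10). The C12–C13 bond comes from a B-alkyl Suzuki–Miyaura coupling of a C9 vinyl group with (Z)-3-iodobut-2-enoic acid. The axial C2 acetate comes from hydride reduction of the 2-ketone on its open α face.
2. Enabling feature: in ring B the sp2 carbon C8 (methylene = masked ketone) is bonded to C9, C9 carries C11 (masked ester), and the ring-fusion bond C5–C10 lies β to C11. C8–C9 is therefore an aldol/Peterson retron and C5–C10 a Giese retron, so ring B equals the cyclobutane C5–C6–C7–C8 with the alkene C9=C10 inserted into its C5–C8 bond.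
3. Key disconnection: both six-membered rings of ester 11 go back to the monocyclic cyclobutanol 9 (β-hydroxysilane, Z-enoate, one controlling stereocentre).
4. Ring order: the four-membered ring is made first (step 1). Ring A (bond C5–C10) and ring B (four- to six-membered, bond C8–C9) form together in step 8.
5. Stereochemistry: the C2 carbinol is set by catalysis (step 3) and relays to C5, C9 and C10 (step 8). It is then erased (step 10) and re-set by C20 and the 4β-methyl group (step 12).

Key step: step 8

Numbering: labdane numbering is used for all compounds, acyclic ones included (C17 = methylene carbon on C8, C20 = methyl on C10, C11 = first side-chain carbon on C9).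
Assumption: the (R)-configured phosphoric acid of step 3 is taken to give the (R)-carbinol 5, as it does with simple aldehydes. If the sense is opposite, its mirror image is used.

Step 1
Reactants: 1 2,2-dimethylpent-4-enal
Product: 3 2-(2-methylpent-4-en-2-yl)cyclobutan-1-one, via oxaspiropentane 2 (not isolated)
Conditions: cyclopropyldiphenylsulfonium tetrafluoroborate, KOH, DMSO, 25 °C; then HBF4 (cat.), Et2O/H2O, 25 °C
Reagents that add atoms: cyclopropyldiphenylsulfonium tetrafluoroborate, C1CC1[S+](c1ccccc1)c1ccccc1.F[B-](F)(F)F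
Why: Johnson–Corey–Chaykovsky-type addition of the sulfonium cyclopropylide to the non-enolisable aldehyde gives 2, whose acid-induced cyclopropylcarbinyl-to-cyclobutyl rearrangement delivers the 2-substituted cyclobutanone; the new centre (C5) is racemic and is erased in step 8.

Step 2
Reactants: 3 2-(2-methylpent-4-en-2-yl)cyclobutan-1-one
Product: 4 3-methyl-3-(2-oxocyclobutyl)butanal
Conditions: O3, CH2Cl2, −78 °C; then Me2S, −78 °C to 25 °C
Reagents that add atoms: ozone, [O-][O+]=O
Why: Ozonolysis with reductive work-up cleaves the only alkene to the C2 aldehyde, and the cyclobutanone is inert to ozone at low temperature.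

Step 3
Reactants: 4 3-methyl-3-(2-oxocyclobutyl)butanal
Product: 5 2-[(4R)-4-hydroxy-2-methylhept-6-yn-2-yl]cyclobutan-1-one
Conditions: allenylboronic acid pinacol ester, (R)-3,3'-bis(2,4,6-triisopropylphenyl)-1,1'-binaphthyl-2,2'-diyl hydrogen phosphate (10 mol %), 4 Å MS, toluene, −20 °C; aq. work-up
Reagents that add atoms: allenylboronic acid pinacol ester, C=C=CB1OC(C)(C)C(C)(C)O1
Why: Phosphoric-acid-catalysed asymmetric propargylation (SE2' allenylboration through a closed six-membered transition state) is aldehyde-selective and sets the C2 carbinol centre by catalyst control, the only stereocentre introduced from outside.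

Step 4
Reactants: 5 2-[(4R)-4-hydroxy-2-methylhept-6-yn-2-yl]cyclobutan-1-one
Product: 6 (4R)-2-methyl-2-(2-oxocyclobutyl)hept-6-yn-4-yl 2,2-dimethylpropanoate
Conditions: t-BuCOCl, pyridine, 4-(dimethylamino)pyridine (10 mol %), CH2Cl2, 0 to 25 °C
Reagents that add atoms: pivaloyl chloride, CC(C)(C)C(=O)Cl
Why: Nucleophile-catalysed acylation drains any hemiketal form through the free secondary alcohol and gives a hindered ester that tolerates cuprate and organocerium reagents and falls off during the hydride reduction of step 9.

Step 5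
Reactants: 6 (4R)-2-methyl-2-(2-oxocyclobutyl)hept-6-yn-4-yl 2,2-dimethylpropanoate
Product: 7 methyl (5S)-7-methyl-7-(2-oxocyclobutyl)-5-(pivaloyloxy)oct-2-ynoate
Conditions: PdCl2 (5 mol %), CuCl2 (2.2 equiv), NaOAc (2.2 equiv), CO (1 atm), MeOH, 25 °C
Reagents that add atoms: carbon monoxide, [C-]#[O+]; methanol, CO
Why: Oxidative alkoxycarbonylation of the terminal alkyne with divalent palladium runs under buffered, base-free conditions, so that the enolisable cyclobutanone survives where acetylide chemistry would not (the descriptor changes only by priority).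

Step 6
Reactants: 7 methyl (5S)-7-methyl-7-(2-oxocyclobutyl)-5-(pivaloyloxy)oct-2-ynoate
Product: 8 methyl (2Z,5R)-3,7-dimethyl-7-(2-oxocyclobutyl)-5-(pivaloyloxy)oct-2-enoate
Conditions: Me2CuLi (1.2 equiv, from CuI and MeLi), THF, −78 °C; sat. aq. NH4Cl at −78 °C
Reagents that add atoms: lithium dimethylcuprate, [Li+].C[Cu-]C
Why: syn-Carbocupration of the ynoate and protonation with retention at −78 °C place methyl and hydrogen cis, that is C1 and the ester cis (Z), and the ynoate reacts with the cuprate far faster than the ketone.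

Step 7
Reactants: 8 methyl (2Z,5R)-3,7-dimethyl-7-(2-oxocyclobutyl)-5-(pivaloyloxy)oct-2-enoate
Product: 9 methyl (2Z,5R)-7-{2-hydroxy-2-[(trimethylsilyl)methyl]cyclobutyl}-3,7-dimethyl-5-(pivaloyloxy)oct-2-enoate
Conditions: Me3SiCH2MgCl (1.3 equiv), CeCl3 (1.3 equiv), THF, −78 °C; H2O
Reagents that add atoms: (trimethylsilyl)methylmagnesium chloride, C[Si](C)(C)C[Mg]Cl
Why: 1,2-Addition of the weakly basic organocerium reagent (first half of a Peterson olefination) goes to the strained ketone rather than to the hindered enoate or pivalate, and both ring diastereomers serve because C5 and C8 lose their configuration in step 8.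

Step 8
Reactants: 9 methyl (2Z,5R)-7-{2-hydroxy-2-[(trimethylsilyl)methyl]cyclobutyl}-3,7-dimethyl-5-(pivaloyloxy)oct-2-enoate
Product: 11 methyl 2α-(pivaloyloxy)-12,13,14,15,16-pentanorlabd-8(17)-en-11-oate, via decalin β-hydroxysilane 10 (not isolated)
Conditions: [Ir(dF(CF3)ppy)2(5,5'-(CF3)2bpy)]PF6 (2 mol %), n-Bu4P[O2P(OMe)2] (25 mol %), PhCF3 (0.01 M), 455 nm LEDs, 25 °C; then TsOH·H2O (20 mol %), 0 °C
Reagents that add atoms: none
Why: Proposed new method: Proton-coupled electron transfer from the tertiary O–H of 9 to the excited iridium complex and the phosphate base gives a cyclobutyloxy radical; strain-driven β-scission of the C8–C5 bond leaves an α-silyl ketone at C8 and a secondary radical at C5, C5 adds to C10 of the Z-enoate (Giese addition), the C9 α-ester radical is reduced by the divalent iridium complex to the ester enolate, the enolate adds to the C8 ketone, and acid then eliminates Me3SiOH from 10 (Peterson), so that C9 and C10 end up inserted into the former C5–C8 bond and the four-membered ring C5–C6–C7–C8 has become the six-membered ring B. The closest known reaction types are the light-driven ring opening of cyclic tertiary alcohols by proton-coupled electron transfer and the photocatalytic formal cycloaddition of cycloalkanols with electron-poor alkenes (β-scission, Giese addition, reduction to the carbanion, aldol closure); not yet shown are the intramolecular version on a cyclobutanol, a β,β-disubstituted acceptor and the Peterson exit. Ring A closes 6-exo-trig (radical, C5–C10) and ring B closes 6-(enolexo)-exo-trig (aldol, C9–C8). C10 and C5 are controlled by the C2 stereocentre through a chair transition state: the pivalate stays equatorial because the axial site is flanked by the axial C4 methyl and the axial C10 substituent, the C6 chain on C5 is equatorial, and the ester of the Z-enoate, being cis to C1, fits only over the small C5–H when C9 is equatorial and C20 axial, whereas the other alkene face would push it into the C4 gem-dimethyl group, which gives the trans ring fusion. C9 is set in the chair aldol closure with the ester equatorial (also the thermodynamic position), and the C8 carbinol centre is of no consequence because it becomes sp2. The step needs scission toward C5 rather than C7 (secured by the more substituted bond), cyclisation faster than 1,5-hydrogen transfer from C1 (secured by the gem-dimethyl group, the activated acceptor and high dilution) and an enolate formed only at C9 (secured by its radical origin, which a base could not achieve next to the more acidic ketone).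

Step 9
Reactants: 11 methyl 2α-(pivaloyloxy)-12,13,14,15,16-pentanorlabd-8(17)-en-11-oate
Product: 12 12,13,14,15,16-pentanorlabd-8(17)-ene-2α,11-diol
Conditions: LiAlH4, Et2O, 0 °C; H2O, aq. NaOH
Reagents that add atoms: none
Why: Hydride reduction converts the C11 ester into the primary alcohol and cleaves the pivalate in the same operation without touching the alkene or any stereocentre.

Step 10
Reactants: 12 12,13,14,15,16-pentanorlabd-8(17)-ene-2α,11-diol
Product: 13 2-oxo-12,13,14,15,16-pentanorlabd-8(17)-en-11-al
Conditions: (n-Pr)4N[RuO4] (5 mol %), N-methylmorpholine N-oxide (3 equiv), 4 Å MS, CH2Cl2, 0 to 25 °C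
Reagents that add atoms: none
Why: Ley–Griffith oxidation takes both alcohols to the carbonyl level under near-neutral anhydrous conditions that spare the β,γ-unsaturated aldehyde and its C9 centre, and it removes the now spent C2 stereocentre.

Step 11
Reactants: 13 2-oxo-12,13,14,15,16-pentanorlabd-8(17)-en-11-al
Product: 14 13,14,15,16-tetranorlabda-8(17),11-dien-2-one
Conditions: Ph3PCH3Br (1.1 equiv), KN(SiMe3)2 (1.05 equiv), THF, 0 °C; then 13, −78 to −20 °C
Reagents that add atoms: methyltriphenylphosphonium bromide, C[P+](c1ccccc1)(c1ccccc1)c1ccccc1.[Br-]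
Why: Wittig methylenation with one equivalent of ylide at low temperature takes the aldehyde, because the C2 ketone between the two quaternary β-carbons C4 and C10 reacts much more slowly.

Step 12
Reactants: 14 13,14,15,16-tetranorlabda-8(17),11-dien-2-one
Product: 15 13,14,15,16-tetranorlabda-8(17),11-dien-2β-ol
Conditions: NaBH4, MeOH, −20 °C
Reagents that add atoms: none
Why: Substrate-controlled hydride reduction: the β face of the C2 ketone is closed by the two syn-axial methyl groups (C20 and the 4β-methyl), so hydride enters from the α face and gives the axial 2β-alcohol.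

Step 13
Reactants: 15 13,14,15,16-tetranorlabda-8(17),11-dien-2β-ol
Product: 16 13,14,15,16-tetranorlabda-8(17),11-dien-2β-yl acetate
Conditions: Ac2O, pyridine, 4-(dimethylamino)pyridine (10 mol %), 40 °C
Reagents that add atoms: acetic anhydride, CC(=O)OC(C)=O
Why: Nucleophile-catalysed acetylation overcomes the hindrance of the axial alcohol and proceeds with retention at C2.

Step 14
Reactants: 17 but-2-ynoic acid
Product: 18 (Z)-3-iodobut-2-enoic acid
Conditions: NaI, AcOH, 110 °C
Reagents that add atoms: sodium iodide, [Na+].[I-]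
Why: Conjugate anti-hydroiodination of the alkynoic acid places iodine and the carboxyl group cis (Z).

Step 15
Reactants: 16 13,14,15,16-tetranorlabda-8(17),11-dien-2β-yl acetate; 18 (Z)-3-iodobut-2-enoic acid
Product: 20 (13Z)-2β-acetoxylabda-8(17),13-dien-15-oic acid, via B-alkyl-9-BBN adduct 19 (not isolated)
Conditions: 9-borabicyclo[3.3.1]nonane dimer (0.55 equiv), THF, 0 to 25 °C; then 18, Pd(dppf)Cl2 (5 mol %), AsPh3 (5 mol %), K3PO4 (4 equiv), DMF/H2O, 25 °C; 1 M HCl
Reagents that add atoms: none
Why: Anti-Markovnikov hydroboration should prefer the outlying vinyl CH2 over the C8 methylene, which is flanked by C9 and shielded by C20, and the B-alkyl Suzuki–Miyaura coupling joins C12 to C13 with retention of the Z geometry while the hindered acetate tolerates phosphate at room temperature.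

**Compound list**
1 | 2,2-dimethylpent-4-enal | C=CCC(C)(C)C=O | starting material
2 | 2-(2-methylpent-4-en-2-yl)-1-oxaspiro[2.2]pentane (racemic) | C=CCC(C)(C)C1OC12CC2 | intermediate
3 | 2-(2-methylpent-4-en-2-yl)cyclobutan-1-one (racemic) | C=CCC(C)(C)C1CCC1=O | intermediate
4 | 3-methyl-3-(2-oxocyclobutyl)butanal (racemic) | O=CCC(C)(C)C1CCC1=O | intermediate
5 | 2-[(4R)-4-hydroxy-2-methylhept-6-yn-2-yl]cyclobutan-1-one (both epimers at the ring carbon) | O=C1CCC1C(C)(C)C[C@H](O)CC#C | intermediate
6 | (4R)-2-methyl-2-(2-oxocyclobutyl)hept-6-yn-4-yl 2,2-dimethylpropanoate (both epimers at the ring carbon) | O=C1CCC1C(C)(C)C[C@H](OC(=O)C(C)(C)C)CC#C | intermediate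
7 | methyl (5S)-7-methyl-7-(2-oxocyclobutyl)-5-(pivaloyloxy)oct-2-ynoate (both epimers at the ring carbon) | O=C1CCC1C(C)(C)C[C@H](OC(=O)C(C)(C)C)CC#CC(=O)OC | intermediate
8 | methyl (2Z,5R)-3,7-dimethyl-7-(2-oxocyclobutyl)-5-(pivaloyloxy)oct-2-enoate (both epimers at the ring carbon) | O=C1CCC1C(C)(C)C[C@H](OC(=O)C(C)(C)C)C/C(C)=C\C(=O)OC | intermediate
9 | methyl (2Z,5R)-7-{2-hydroxy-2-[(trimethylsilyl)methyl]cyclobutyl}-3,7-dimethyl-5-(pivaloyloxy)oct-2-enoate (all ring diastereomers) | C[Si](C)(C)CC1(O)CCC1C(C)(C)C[C@H](OC(=O)C(C)(C)C)C/C(C)=C\C(=O)OC | intermediate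
10 | methyl 8-hydroxy-2α-(pivaloyloxy)-17-(trimethylsilyl)-12,13,14,15,16-pentanorlabdan-11-oate (trans-decalin, 5α-H, 9α-H, 10β-CH3, C8 undefined) | C[Si](C)(C)CC1(O)CC[C@H]2C(C)(C)C[C@H](OC(=O)C(C)(C)C)C[C@]2(C)[C@H]1C(=O)OC | intermediate
11 | methyl 2α-(pivaloyloxy)-12,13,14,15,16-pentanorlabd-8(17)-en-11-oate (5α-H, 9α-H, 10β-CH3, equatorial 2α-ester) | C=C1CC[C@H]2C(C)(C)C[C@H](OC(=O)C(C)(C)C)C[C@]2(C)[C@H]1C(=O)OC | intermediate
12 | 12,13,14,15,16-pentanorlabd-8(17)-ene-2α,11-diol (5α-H, 9α-H, 10β-CH3) | C=C1CC[C@H]2C(C)(C)C[C@H](O)C[C@]2(C)[C@H]1CO | intermediate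
13 | 2-oxo-12,13,14,15,16-pentanorlabd-8(17)-en-11-al (5α-H, 9α-H, 10β-CH3) | C=C1CC[C@H]2C(C)(C)CC(=O)C[C@]2(C)[C@H]1C=O | intermediate
14 | 13,14,15,16-tetranorlabda-8(17),11-dien-2-one (5α-H, 9α-H, 10β-CH3) | C=C1CC[C@H]2C(C)(C)CC(=O)C[C@]2(C)[C@H]1C=C | intermediate
15 | 13,14,15,16-tetranorlabda-8(17),11-dien-2β-ol (axial OH) | C=C1CC[C@H]2C(C)(C)C[C@@H](O)C[C@]2(C)[C@H]1C=C | intermediate
16 | 13,14,15,16-tetranorlabda-8(17),11-dien-2β-yl acetate | C=C1CC[C@H]2C(C)(C)C[C@@H](OC(C)=O)C[C@]2(C)[C@H]1C=C | intermediate
17 | but-2-ynoic acid | CC#CC(=O)O | starting material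
18 | (Z)-3-iodobut-2-enoic acid | C/C(I)=C/C(=O)O | intermediate
19 | 12-(9-borabicyclo[3.3.1]nonan-9-yl)-13,14,15,16-tetranorlabd-8(17)-en-2β-yl acetate | C=C1CC[C@H]2C(C)(C)C[C@@H](OC(C)=O)C[C@]2(C)[C@H]1CCB1C2CCCC1CCC2 | intermediate
20 | (13Z)-2β-acetoxylabda-8(17),13-dien-15-oic acid | C=C1CC[C@H]2C(C)(C)C[C@@H](OC(C)=O)C[C@]2(C)[C@H]1CC/C(C)=C\C(=O)O | target

Total step count: 15. Longest linear sequence: 14 (steps 1–13 and 15).

**Steps most likely to fail**

Step 8.
- What may go wrong: the ester enolate may be protonated before it reaches the ketone. The C5 radical may be lost by 1,5-hydrogen transfer from C1. The α-silyl ketone may lose its silyl group. Reduction of the C9 radical by the spent photocatalyst may be too slow.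
- Fallback: an all-radical ring expansion built from known reaction types, setting out from 8 and returning at 11.
  - Wittig methylenation of 8 gives the methylidenecyclobutane F1.
  - Hydroboration with 9-borabicyclo[3.3.1]nonane and perborate oxidation gives the primary alcohol F2.
  - An Appel reaction (I2, PPh3, imidazole) gives the iodide F3.
  - Irradiation of F3 with (n-Bu3Sn)2 in hot benzene starts an iodine-atom-transfer cascade. The cyclobutylcarbinyl radical fragments to the C5 radical and a C8 vinyl group. C5 closes ring A by the same 6-exo Giese addition. The electrophilic C9 radical closes ring B 6-exo onto the vinyl group, and the C17 radical takes iodine from F3 to give the decalin iodide F4.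
  - Elimination with 1,8-diazabicyclo[5.4.0]undec-7-ene leads to 11.

Step 15.
- What may go wrong: hydroboration of the C8 methylene may compete with that of the vinyl group. Transmetalation may be sluggish in the presence of the carboxylate. The acetate may be slowly hydrolysed.
- Fallback: sets out from 16 (and 18) and returns at 20.
  - The more discriminating disiamylborane followed by perborate gives the primary alcohol F5.
  - An Appel reaction gives the iodide F6.
  - Acid 18 is converted with allyl bromide and K2CO3 into the allyl ester F7.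
  - Zinc insertion into F6 and Negishi coupling with F7 under Pd(dppf)Cl2 give the allyl labdadienoate F8.
  - Tsuji–Trost deallylation with Pd(PPh3)4 and morpholine frees 20 without touching the acetate.

Step 11.
- What may go wrong: the ylide may attack the C2 ketone as well. Base may shift the C8=C17 double bond into conjugation with the aldehyde or epimerise C9.
- Fallback: the two carbonyl groups are unveiled one after the other, setting out from 12 and returning at 14.
  - Oxidation with 2,2,6,6-tetramethylpiperidine-1-oxyl and PhI(OAc)2 selects the primary alcohol and gives the hydroxy aldehyde F9.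
  - Wittig methylenation with excess ylide gives the dienol F10.
  - Ley–Griffith oxidation of the remaining 2α-alcohol gives 14.

**Further compounds**
F1 | step 8 | methyl (2Z,5R)-3,7-dimethyl-7-(2-methylidenecyclobutyl)-5-(pivaloyloxy)oct-2-enoate | C=C1CCC1C(C)(C)C[C@H](OC(=O)C(C)(C)C)C/C(C)=C\C(=O)OC
F2 | step 8 | methyl (2Z,5R)-7-[2-(hydroxymethyl)cyclobutyl]-3,7-dimethyl-5-(pivaloyloxy)oct-2-enoate | OCC1CCC1C(C)(C)C[C@H](OC(=O)C(C)(C)C)C/C(C)=C\C(=O)OC
F3 | step 8 | methyl (2Z,5R)-7-[2-(iodomethyl)cyclobutyl]-3,7-dimethyl-5-(pivaloyloxy)oct-2-enoate | ICC1CCC1C(C)(C)C[C@H](OC(=O)C(C)(C)C)C/C(C)=C\C(=O)OC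
F4 | step 8 | methyl 17-iodo-2α-(pivaloyloxy)-12,13,14,15,16-pentanorlabdan-11-oate | ICC1CC[C@H]2C(C)(C)C[C@H](OC(=O)C(C)(C)C)C[C@]2(C)[C@H]1C(=O)OC
F5 | step 15 | 12-hydroxy-13,14,15,16-tetranorlabd-8(17)-en-2β-yl acetate | C=C1CC[C@H]2C(C)(C)C[C@@H](OC(C)=O)C[C@]2(C)[C@H]1CCO
F6 | step 15 | 12-iodo-13,14,15,16-tetranorlabd-8(17)-en-2β-yl acetate | C=C1CC[C@H]2C(C)(C)C[C@@H](OC(C)=O)C[C@]2(C)[C@H]1CCI
F7 | step 15 | allyl (Z)-3-iodobut-2-enoate | C/C(I)=C/C(=O)OCC=C
F8 | step 15 | allyl (13Z)-2β-acetoxylabda-8(17),13-dien-15-oate | C=C1CC[C@H]2C(C)(C)C[C@@H](OC(C)=O)C[C@]2(C)[C@H]1CC/C(C)=C\C(=O)OCC=C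
F9 | step 11 | 2α-hydroxy-12,13,14,15,16-pentanorlabd-8(17)-en-11-al | C=C1CC[C@H]2C(C)(C)C[C@H](O)C[C@]2(C)[C@H]1C=O
F10 | step 11 | 13,14,15,16-tetranorlabda-8(17),11-dien-2α-ol | C=C1CC[C@H]2C(C)(C)C[C@H](O)C[C@]2(C)[C@H]1C=C
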